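**Retrosynthetic overview**

1. Numbering used here: C1 (CH–OAc), C2 (CH2), C3 (butenolide β-carbon), C4 (α-carbon, Me), C5 (C=O), C6 (lactone O–CH), C7=C8(Me), C9, C10, C11–C12(Me) (oxirane), C13, C14, C15=C16(Me), C16 bonded to C1. Enabling feature: C3–C6 is the one bond shared by the five-membered lactone and the fourteen-membered carbocycle; C6 carries the lactone oxygen next to the C7=C8 olefin (a masked enal carbonyl), and C3 is the β-carbon of a Z α-methylacrylate whose ester sits cis to it.
2. Last disconnection: C3–C6, opened to an acyclic (Z)-β-triflyloxy-α-methylacrylate/enal. Forward, a Nozaki–Hiyama–Kishi ring closure makes the carbocycle and the C6 alkoxide closes the butenolide on the cis ester in the same operation, setting C6.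
3. Seco chain: C1–C2 by an enantioselective vinylogous Mukaiyama aldol onto a C1 enal (sets C1, brings C2–C5); the enal comes from allylic oxidation of the terminal E-methyl of a nerol-derived chain.
4. C9–C10 by alkylation of the acetoacetate dianion with the triflate of (2S,3R)-epoxynerol; C7=C8(Me) from the resulting β-keto ester via Z enol triflate and methyl cross-coupling; C11/C12 from asymmetric epoxidation of nerol.
5. Ring order: oxirane first (step 1); carbocycle and butenolide together in the last step.

Key step: step 15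

Remark: in the target C10 and C13 lie on the same face of the oxirane (11S,12R), i.e. it is the epoxide of a Z olefin; this is taken as drawn, which is why nerol and not geraniol is the starting material.

**Route**

Step 1
Reactants: 1 nerol
Product: 2 (2S,3R)-2,3-epoxynerol
Conditions: Ti(OiPr)4 (5 mol%), L-(+)-diethyl tartrate (6 mol%), t-BuOOH (in decane), 4 Å molecular sieves, CH2Cl2, −20 °C
Reagents that add atoms: tert-butyl hydroperoxide, CC(C)(C)OO
Why: Sharpless asymmetric epoxidation: the titanium tartrate binds the allylic hydroxyl so only the C2 olefin of nerol reacts, L-(+)-tartrate should deliver oxygen to the face that gives the 2S,3R epoxy alcohol, and the Z geometry is carried into the cis-oxirane (sets C11 and C12).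

Step 2
Reactants: 2 (2S,3R)-2,3-epoxynerol; 3 methyl acetoacetate
Product: 5 methyl 5-[(2S,3R)-3-methyl-3-(4-methylpent-3-en-1-yl)oxiran-2-yl]-3-oxopentanoate, via epoxy triflate 4 (not isolated)
Conditions: 2, Tf2O, 2,6-lutidine, CH2Cl2, −78 °C; cold solution cannulated into the dianion of 3 (3 equiv; NaH, then n-BuLi, THF, 0 °C) at −78 → −20 °C; aq. NH4Cl
Reagents that add atoms: none
Why: SN2 alkylation of a β-keto ester dianion at its terminal carbon: the primary triflate should be displaced at −78 °C much faster than the trisubstituted oxirane is opened, so C9–C10 forms with the epoxide stereocentres untouched.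

Step 3
Reactants: 5 β-keto ester
Product: 6 methyl (2Z)-5-[(2S,3R)-3-methyl-3-(4-methylpent-3-en-1-yl)oxiran-2-yl]-3-{[(trifluoromethyl)sulfonyl]oxy}pent-2-enoate
Conditions: NaH, THF, 0 °C; PhNTf2, 0 °C → rt
Reagents that add atoms: N-phenylbis(trifluoromethanesulfonimide), O=S(=O)(N(c1ccccc1)S(=O)(=O)C(F)(F)F)C(F)(F)F
Why: O-sulfonylation of the chelated sodium enolate of a β-keto ester places the triflate cis to the ester (Z), the geometry that step 4 turns into the E trisubstituted olefin.

Step 4
Reactants: 6 Z enol triflate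
Product: 7 methyl (2E,6S,7R)-6,7-epoxy-3,7,11-trimethyldodeca-2,10-dienoate
Conditions: Pd(PPh3)4 (5 mol%), Me2Zn, THF, 0 °C → rt
Reagents that add atoms: dimethylzinc, C[Zn]C
Why: Negishi cross-coupling of an enol triflate proceeds with retention of olefin geometry, so methyl replaces the triflate and C7=C8 is formed as the E isomer, while the oxirane is inert to the mild organozinc.

Step 5
Reactants: 7 epoxy enoate
Product: 8 (2E,6S,7R)-6,7-epoxy-3,7,11-trimethyldodeca-2,10-dien-1-ol
Conditions: iBu2AlH (2.3 equiv), CH2Cl2, −78 °C; aq. KNaC4H4O6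
Reagents that add atoms: none
Why: 1,2-reduction of an α,β-unsaturated ester by a dialkylaluminium hydride at −78 °C stops at the allylic alcohol and is too cold to open the trisubstituted oxirane.

Step 6
Reactants: 8 allylic alcohol
Product: 9 tert-butyl{[(2E,6S,7R)-6,7-epoxy-3,7,11-trimethyldodeca-2,10-dien-1-yl]oxy}dimethylsilane
Conditions: t-BuMe2SiCl, imidazole, CH2Cl2, 0 °C → rt
Reagents that add atoms: tert-butyldimethylsilyl chloride, CC(C)(C)[Si](C)(C)Cl
Why: Standard silylation of a primary allylic alcohol; the silyl ether masks C6–OH and lowers the reactivity of the C7=C8 olefin toward the allylic oxidation that follows.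

Step 7
Reactants: 9 silyl ether
Product: 11 (2E,6R,7S,10E)-12-[(tert-butyldimethylsilyl)oxy]-6,7-epoxy-2,6,10-trimethyldodeca-2,10-dienal, via allylic alcohol 10 (not isolated)
Conditions: SeO2 (0.3 equiv), t-BuOOH (in decane), CH2Cl2, 0 °C → rt; crude product, MnO2, CH2Cl2, rt
Reagents that add atoms: selenium dioxide (catalytic oxygen carrier), O=[Se]=O; tert-butyl hydroperoxide (stoichiometric oxygen source), CC(C)(C)OO
Why: Selenium dioxide allylic oxidation (ene reaction, then [2,3]-sigmatropic shift) should attack the E-methyl of the terminal, most electron-rich gem-dimethyl olefin and give the E 2-methyl allylic alcohol, which MnO2 takes on to the enal without touching silyl ether or oxirane.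

Step 8
Reactants: 12 methyl 2-methyl-3-oxobutanoate
Product: 13 methyl 2-methyl-3-[(trimethylsilyl)oxy]but-2-enoate
Conditions: Me3SiCl, Et3N, hexane, rt
Reagents that add atoms: chlorotrimethylsilane, C[Si](C)(C)Cl
Why: Silylation of the enol form of a β-keto ester with a chlorosilane and an amine base is the standard route to 3-silyloxy enoates.

Step 9
Reactants: 13 silyl enol ether
Product: 14 1-methoxy-2-methyl-1,3-bis[(trimethylsilyl)oxy]buta-1,3-diene
Conditions: LiN(iPr)2, THF, −78 °C; Me3SiCl, −78 °C → rt
Reagents that add atoms: chlorotrimethylsilane, C[Si](C)(C)Cl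
Why: γ-Deprotonation of the vinylogous ester by a lithium amide and O-silylation of the dienolate is the standard preparation of 1,3-bis(silyloxy)dienes.

Step 10
Reactants: 11 enal; 14 bis-silyl diene
Product: 16 methyl (5R,6E,10R,11S,14E)-16-[(tert-butyldimethylsilyl)oxy]-10,11-epoxy-5-hydroxy-2,6,10,14-tetramethyl-3-oxohexadeca-6,14-dienoate (C2 epimers), via bis-silyl aldol adduct 15 (not isolated)
Conditions: Ti(OiPr)4 (10 mol%), (R)-BINOL (10 mol%), 4 Å molecular sieves, THF, −78 → −20 °C; then PPTS (cat.), MeOH, 0 °C
Reagents that add atoms: none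
Why: Catalytic enantioselective vinylogous Mukaiyama aldol: the titanium–BINOL complex activates the enal carbonyl for 1,2-attack by the terminal CH2 of the diene, (R)-BINOL is expected by analogy with titanium–BINOL additions to aldehydes to give the 1R carbinol (to be confirmed as MTPA esters), the weakly Lewis acidic alkoxide catalyst should leave the oxirane alone, and the C4 methyl centre forms as a mixture that is erased in step 12.

Step 11
Reactants: 16 δ-hydroxy β-keto ester
Product: 17 methyl (5R,6E,10R,11S,14E)-5-acetoxy-16-[(tert-butyldimethylsilyl)oxy]-10,11-epoxy-2,6,10,14-tetramethyl-3-oxohexadeca-6,14-dienoate (C2 epimers)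
Conditions: Ac2O, pyridine, DMAP (cat.), CH2Cl2, 0 °C
Reagents that add atoms: acetic anhydride, CC(=O)OC(C)=O
Why: Acylation of the secondary allylic alcohol under nucleophilic catalysis at 0 °C is faster than O-acylation of the β-keto ester enol, installs the acetate of the target and blocks lactonisation of the δ-hydroxy β-keto ester.

Step 12
Reactants: 17 δ-acetoxy β-keto ester
Product: 18 methyl (2Z,5R,6E,10R,11S,14E)-5-acetoxy-16-[(tert-butyldimethylsilyl)oxy]-10,11-epoxy-2,6,10,14-tetramethyl-3-{[(trifluoromethyl)sulfonyl]oxy}hexadeca-2,6,14-trienoate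
Conditions: NaH (1.0 equiv), THF, 0 °C; PhNTf2, 0 °C → rt
Reagents that add atoms: N-phenylbis(trifluoromethanesulfonimide), O=S(=O)(N(c1ccccc1)S(=O)(=O)C(F)(F)F)C(F)(F)F
Why: With one equivalent of NaH only the doubly activated C4–H is removed, so the β-acetoxy group should not be eliminated, and O-sulfonylation of the chelated sodium enolate gives the Z enol triflate with the triflate cis to the ester, as needed for lactonisation in step 15.

Step 13
Reactants: 18 silyl ether
Product: 19 methyl (2Z,5R,6E,10R,11S,14E)-5-acetoxy-10,11-epoxy-16-hydroxy-2,6,10,14-tetramethyl-3-{[(trifluoromethyl)sulfonyl]oxy}hexadeca-2,6,14-trienoate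
Conditions: HF·pyridine, pyridine, THF, 0 °C
Reagents that add atoms: none
Why: Pyridine-buffered fluoride cleaves the primary silyl ether, while enol triflate, acetate, methyl ester and trisubstituted oxirane are expected to be stable at 0 °C.

Step 14
Reactants: 19 allylic alcohol
Product: 20 methyl (2Z,5R,6E,10R,11S,14E)-5-acetoxy-10,11-epoxy-2,6,10,14-tetramethyl-16-oxo-3-{[(trifluoromethyl)sulfonyl]oxy}hexadeca-2,6,14-trienoate
Conditions: MnO2, CH2Cl2, rt
Reagents that add atoms: none
Why: MnO2 oxidises the primary allylic alcohol to the E enal under neutral conditions without isomerising the olefin or touching the other functions.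

Step 15
Reactants: 20 seco enal enol triflate
Product: 22 target CNP0302675.1 [(2R,7S,8R,13R)-13-acetoxy-7,8-epoxycembra-1(15),3E,11E-trien-16,2-olide; 1R,6R,11S,12R in the route numbering], via macrocyclic chromium alkoxide 21 (not isolated)
Conditions: CrCl2 (6 equiv), chiral 2-(2-sulfonamidophenyl)oxazoline ligand (6.6 equiv, antipode selected for 6R), Et3N (6.6 equiv), NiCl2 (0.5 equiv), THF, rt; 20 added by syringe pump over 12 h (final 2 mM); aq. ethylenediamine work-up
Reagents that add atoms: none
Why: Zerovalent nickel (from NiCl2 and divalent chromium) inserts into the C3–OTf bond of the electron-poor Z enol triflate, the alkenyl group passes to trivalent chromium with retention of geometry, and the alkenylchromium adds 1,2 to the C6 enal carbonyl; the closest known reaction type is the Nozaki–Hiyama–Kishi macrocyclisation of alkenyl iodides or triflates onto aldehydes, including additions of (Z)-β-halo acrylates that give butenolides directly. The fourteen-membered carbocycle closes by a 14-exo-trig addition to C=O, and the C6 chromium alkoxide, held cis to the C5 methyl ester across C3=C4, then closes the butenolide by 5-exo-trig acyl substitution with loss of methoxide, so two rings and the last stereocentre arise from an open chain in one operation. The new C6 stereocentre is set under reagent control by the chiral sulfonamide ligand on chromium, because C1 and the C11–C12 oxirane are remote from the reacting carbons; the ligand antipode that gives 6R is fixed in a matched-pair test. The step needs 1,2- over 1,4-addition and aldehyde over ester, acetate and oxirane, which the oxophilic, weakly basic alkenylchromium secures, and it needs nickel to choose the triflate over the C1 allylic acetate, which the much faster insertion into the sp2 C–OTf bond next to the ester secures. Ring closure over oligomerisation is favoured by slow addition to high dilution and by the three geometrically defined olefins and the cis-oxirane, which limit the conformations of the seco chain. The irreversible lactonisation removes the alkoxide and so prevents retro-addition.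

**Compound list**

1 | nerol, (2Z)-3,7-dimethylocta-2,6-dien-1-ol | CC(C)=CCC/C(C)=C\CO | starting material
2 | [(2S,3R)-3-methyl-3-(4-methylpent-3-en-1-yl)oxiran-2-yl]methanol, (2S,3R)-2,3-epoxynerol | CC(C)=CCC[C@@]1(C)O[C@H]1CO | intermediate
3 | methyl acetoacetate | COC(=O)CC(C)=O | starting material
4 | trifluoromethanesulfonate of 2 | CC(C)=CCC[C@@]1(C)O[C@H]1COS(=O)(=O)C(F)(F)F | intermediate (not isolated)
5 | methyl 5-[(2S,3R)-3-methyl-3-(4-methylpent-3-en-1-yl)oxiran-2-yl]-3-oxopentanoate | CC(C)=CCC[C@@]1(C)O[C@H]1CCC(=O)CC(=O)OC | intermediate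
6 | methyl (2Z)-5-[(2S,3R)-3-methyl-3-(4-methylpent-3-en-1-yl)oxiran-2-yl]-3-{[(trifluoromethyl)sulfonyl]oxy}pent-2-enoate | CC(C)=CCC[C@@]1(C)O[C@H]1CC/C(OS(=O)(=O)C(F)(F)F)=C/C(=O)OC | intermediate
7 | methyl (2E,6S,7R)-6,7-epoxy-3,7,11-trimethyldodeca-2,10-dienoate (cis-oxirane) | CC(C)=CCC[C@@]1(C)O[C@H]1CC/C(C)=C/C(=O)OC | intermediate
8 | (2E,6S,7R)-6,7-epoxy-3,7,11-trimethyldodeca-2,10-dien-1-ol | CC(C)=CCC[C@@]1(C)O[C@H]1CC/C(C)=C/CO | intermediate
9 | tert-butyldimethylsilyl ether of 8 | CC(C)=CCC[C@@]1(C)O[C@H]1CC/C(C)=C/CO[Si](C)(C)C(C)(C)C | intermediate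
10 | (2E,6R,7S,10E)-12-[(tert-butyldimethylsilyl)oxy]-6,7-epoxy-2,6,10-trimethyldodeca-2,10-dien-1-ol | OC/C(C)=C/CC[C@@]1(C)O[C@H]1CC/C(C)=C/CO[Si](C)(C)C(C)(C)C | intermediate (not isolated)
11 | (2E,6R,7S,10E)-12-[(tert-butyldimethylsilyl)oxy]-6,7-epoxy-2,6,10-trimethyldodeca-2,10-dienal | O=C/C(C)=C/CC[C@@]1(C)O[C@H]1CC/C(C)=C/CO[Si](C)(C)C(C)(C)C | intermediate
12 | methyl 2-methyl-3-oxobutanoate | COC(=O)C(C)C(C)=O | starting material
13 | methyl 2-methyl-3-[(trimethylsilyl)oxy]but-2-enoate (E/Z mixture) | COC(=O)C(C)=C(C)O[Si](C)(C)C | intermediate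
14 | 1-methoxy-2-methyl-1,3-bis[(trimethylsilyl)oxy]buta-1,3-diene | COC(O[Si](C)(C)C)=C(C)C(=C)O[Si](C)(C)C | intermediate
15 | bis-silyl aldol adduct (5-O-trimethylsilyl ether, drawn as the 3-silyl enol ether) | COC(=O)C(C)=C(C[C@@H](O[Si](C)(C)C)/C(C)=C/CC[C@@]1(C)O[C@H]1CC/C(C)=C/CO[Si](C)(C)C(C)(C)C)O[Si](C)(C)C | intermediate (not isolated)
16 | methyl (5R,6E,10R,11S,14E)-16-[(tert-butyldimethylsilyl)oxy]-10,11-epoxy-5-hydroxy-2,6,10,14-tetramethyl-3-oxohexadeca-6,14-dienoate (C2 epimers) | COC(=O)C(C)C(=O)C[C@@H](O)/C(C)=C/CC[C@@]1(C)O[C@H]1CC/C(C)=C/CO[Si](C)(C)C(C)(C)C | intermediate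
17 | 5-O-acetate of 16 (C2 epimers) | COC(=O)C(C)C(=O)C[C@@H](OC(C)=O)/C(C)=C/CC[C@@]1(C)O[C@H]1CC/C(C)=C/CO[Si](C)(C)C(C)(C)C | intermediate
18 | methyl (2Z,5R,6E,10R,11S,14E)-5-acetoxy-16-[(tert-butyldimethylsilyl)oxy]-10,11-epoxy-2,6,10,14-tetramethyl-3-{[(trifluoromethyl)sulfonyl]oxy}hexadeca-2,6,14-trienoate | COC(=O)/C(C)=C(OS(=O)(=O)C(F)(F)F)/C[C@@H](OC(C)=O)/C(C)=C/CC[C@@]1(C)O[C@H]1CC/C(C)=C/CO[Si](C)(C)C(C)(C)C | intermediate
19 | methyl (2Z,5R,6E,10R,11S,14E)-5-acetoxy-10,11-epoxy-16-hydroxy-2,6,10,14-tetramethyl-3-{[(trifluoromethyl)sulfonyl]oxy}hexadeca-2,6,14-trienoate | COC(=O)/C(C)=C(OS(=O)(=O)C(F)(F)F)/C[C@@H](OC(C)=O)/C(C)=C/CC[C@@]1(C)O[C@H]1CC/C(C)=C/CO | intermediate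
20 | methyl (2Z,5R,6E,10R,11S,14E)-5-acetoxy-10,11-epoxy-2,6,10,14-tetramethyl-16-oxo-3-{[(trifluoromethyl)sulfonyl]oxy}hexadeca-2,6,14-trienoate | COC(=O)/C(C)=C(OS(=O)(=O)C(F)(F)F)/C[C@@H](OC(C)=O)/C(C)=C/CC[C@@]1(C)O[C@H]1CC/C(C)=C/C=O | intermediate
21 | fourteen-membered (Z)-γ-hydroxy-α-methyl enoate with C3–C6 formed (present as its chromium alkoxide; drawn as the free 6R alcohol) | CC(=O)O[C@@H]1C/C(=C(C)/C(=O)OC)[C@H](O)/C=C(\C)CC[C@@H]2O[C@]2(C)CC/C=C/1C | intermediate (not isolated)
22 | CNP0302675.1, (2R,7S,8R,13R)-13-acetoxy-7,8-epoxycembra-1(15),3E,11E-trien-16,2-olide | CC(=O)O[C@@H]1CC2=C(C)C(=O)O[C@@H]2/C=C(\C)CC[C@@H]2O[C@]2(C)CC/C=C/1C | target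

**Step count and risks**

Total step count: 15. Longest linear sequence: 13 steps (steps 1–7 and 10–15, from nerol); steps 8–9 are a two-step side branch.

Steps most likely to fail:

1. Step 15. What may go wrong: the alkenylchromium adds to the enal with poor facial selectivity at C6 because the folding of the seco chain overrides the ligand, or intermolecular coupling outruns ring closure. The fallback separates ring closure from the control of C6. Compound 20 is cyclised with CrCl2/NiCl2 alone in DMSO–THF at 1 mM, the conditions with the broadest precedent for macrocyclic ring closure, and both C6 epimers are accepted. Compound 22 is separated, and the (6S)-epimer of the target F1 is deprotonated at C6 (LiN(SiMe3)2, THF, −78 °C) to the lithium 2-furanolate F2, in which C6 is planar. This is the known γ-deprotonation of butenolides and should be preferred over the C2 methylene because it creates the aromatic 2-oxyfuran. Kinetic protonation of F2 at −78 °C (AcOH, or a hindered phenol if the face selectivity needs tuning) should return the α,β-unsaturated lactone as a C6 mixture, from which 22 is collected and F1 is recycled. The fallback sets out from 20 and rejoins the route at 22.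

2. Step 2. What may go wrong: the strongly basic dianion opens or eliminates the oxirane next to the triflate, or the triflate decomposes before it is alkylated. The fallback avoids displacement next to the oxirane and makes the C8–C9 bond by sp3–sp2 cross-coupling instead. From 2, oxidation (SO3·pyridine, DMSO, iPr2NEt) should give the epoxy aldehyde F3, and Wittig methylenation (Ph3P=CH2 from Ph3PCH3Br and KN(SiMe3)2) the vinyl oxirane F4. Hydroboration with 9-BBN-H should give the B-alkyl borane F5, used in solution. F5 is coupled (Pd(dppf)Cl2, AsPh3, Cs2CO3, DMF–THF–H2O, rt) with methyl (2E)-3-{[(trifluoromethyl)sulfonyl]oxy}but-2-enoate F6, made from 3 under non-chelating conditions (Tf2O, aqueous Me4NOH, hexane). B-alkyl Suzuki–Miyaura coupling retains the olefin geometry of F6 and should deliver 7, where the route is rejoined.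

3. Step 10. What may go wrong: insufficient facial selectivity at C1 with an α-branched enal and a 2-substituted diene, or slow turnover with erosion by the uncatalysed background aldol. The fallback replaces catalyst control by a stoichiometric chiral acetate enolate followed by a decarboxylative Claisen homologation. From 11, doubly deprotonated (R)-2-hydroxy-1,2,2-triphenylethyl acetate (LiN(iPr)2, then MgBr2, THF, −110 °C) should give the β-hydroxy ester F7 with the 1R configuration. The (R)-reagent is known to give (R)-β-hydroxy acids when the aldehyde substituent outranks CH2, as it does here. KOH in aqueous methanol should release the β-hydroxy acid F8 and the recoverable diol. Activation with carbonyldiimidazole to the acyl imidazolide F9 (not isolated) and reaction with Mg(O2CCH(CH3)CO2CH3)2 should give, after loss of CO2, compound 16, where the route is rejoined. No Lewis acid stronger than the magnesium enolate meets the oxirane.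

**Further compounds**

F1 | step 15 | (6S)-epimer of 22 | CC(=O)O[C@@H]1CC2=C(C)C(=O)O[C@H]2/C=C(\C)CC[C@@H]2O[C@]2(C)CC/C=C/1C
F2 | step 15 | lithium 2-furanolate of the macrocycle (C6 planar) | [Li+].CC(=O)O[C@@H]1Cc2c(C)c([O-])oc2/C=C(\C)CC[C@@H]2O[C@]2(C)CC/C=C/1C
F3 | step 2 | (2R,3R)-3-methyl-3-(4-methylpent-3-en-1-yl)oxirane-2-carbaldehyde | CC(C)=CCC[C@@]1(C)O[C@H]1C=O
F4 | step 2 | (2S,3R)-2-ethenyl-3-methyl-3-(4-methylpent-3-en-1-yl)oxirane | CC(C)=CCC[C@@]1(C)O[C@H]1C=C
F5 | step 2 | 9-{2-[(2S,3R)-3-methyl-3-(4-methylpent-3-en-1-yl)oxiran-2-yl]ethyl}-9-borabicyclo[3.3.1]nonane | CC(C)=CCC[C@@]1(C)O[C@H]1CCB1C2CCCC1CCC2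
F6 | step 2 | methyl (2E)-3-{[(trifluoromethyl)sulfonyl]oxy}but-2-enoate | COC(=O)/C=C(\C)OS(=O)(=O)C(F)(F)F
F7 | step 10 | (1R)-2-hydroxy-1,2,2-triphenylethyl (3R,4E,8R,9S,12E)-14-[(tert-butyldimethylsilyl)oxy]-8,9-epoxy-3-hydroxy-4,8,12-trimethyltetradeca-4,12-dienoate | O=C(C[C@@H](O)/C(C)=C/CC[C@@]1(C)O[C@H]1CC/C(C)=C/CO[Si](C)(C)C(C)(C)C)O[C@H](c1ccccc1)C(O)(c1ccccc1)c1ccccc1
F8 | step 10 | (3R,4E,8R,9S,12E)-14-[(tert-butyldimethylsilyl)oxy]-8,9-epoxy-3-hydroxy-4,8,12-trimethyltetradeca-4,12-dienoic acid | OC(=O)C[C@@H](O)/C(C)=C/CC[C@@]1(C)O[C@H]1CC/C(C)=C/CO[Si](C)(C)C(C)(C)C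
F9 | step 10 | acyl imidazolide of F8 | O=C(C[C@@H](O)/C(C)=C/CC[C@@]1(C)O[C@H]1CC/C(C)=C/CO[Si](C)(C)C(C)(C)C)n1ccnc1
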